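There is far more free monomer than initiator in this flask, 200 to one by charge, and that ratio is where I begin.

| setting | red | green | flask |
|---|---|---|---|
| free monomer | 1.1 M | 1.1 M | 1.1 M |
| initiator | 2.8 mM | 4.1 mM | 5.5 mM |
| remark | run made earlier | run made earlier |  |
| time |  |  | 3.0 h |

| run | time / h | monomer in chains / % | free monomer / % |
|---|---|---|---|
| red | 0.200 | 8.0 | 90.8 |
| red | 0.500 | 33.4 | 66.9 |
| red | 1.00 | 56.6 | 40.8 |
| red | 1.50 | 66.8 | 37.7 |
| red | 2.00 | 66.8 | 32.2 |
| red | 3.00 | 70.5 | 29.7 |
| red | 4.00 | 72.6 | 26.4 |
| green | 0.250 | 16.9 | 82.9 |
| green | 0.417 | 34.9 | 67.0 |
| green | 0.667 | 54.5 | 45.6 |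
| green | 1.00 | 65.1 | 36.1 |
| green | 1.50 | 69.7 | 29.1 |
| green | 2.50 | 72.4 | 27.3 |
| green | 4.00 | 75.1 | 23.0 |

(each reading ± 1 percentage point)

- the average divides the monomer in chains by the number of chains begun, living and dead together
- the numbers in the tables scatter with a standard deviation of 1 percentage point
- the earlier runs do not show the number of chains; that part of a forecast is a guess

- average number of monomer units in a chain (chains begun, living or dead) at 3.0 h
- part of the free monomer that has reacted at 3.0 h

I build the flask up one process at a time. With growth by itself, each initiator begins one chain and the whole charge of free monomer goes into chains, so the average chain has 200 units.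

Next I add what stops growth. In both runs the curves bend and then creep, so the number must be multiplied by the part that has reacted. At 3.0 h the red run has reacted 70.3%. The green run, by the mean of its readings at 2.50 h and 4.00 h, has reacted 74.8%. Carrying that step on to this flask's initiator gives 79.7%, a reading with their scatter in it. So the number becomes 160, the units per initiator charged, which is reacted monomer divided by initiator charged.

Last comes the initiator that begins no chain, which these runs do not show. If one chain takes one initiator, the average is my number divided by the share of initiator that began a chain, the initiator efficiency. I commit to 79.7% reacted and to 160 as the number to divide, with that share unread.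

The forecast gives 175 units and 78% reacted, against my 79.7%, and says “Efficiency is unknown”. The flask gives 873 units and 77.3%.

    free monomer + initiator → living end + monomer in chains (k = 0.00650 M⁻¹ min⁻¹)
    free monomer + living end → monomer in chains + living end, rate k2*[living end]*[free monomer] (k = 69.0 M⁻¹ min⁻¹)
    living end + monomer in chains → dead end A (k = 0.0850 M⁻¹ min⁻¹)
    2 initiator → spent initiator B (k = 3.30 M⁻¹ min⁻¹)

Held against 873, my 160 gives a share of 18.3% for this flask. Growth ran while living ends stood: monomer in chains reached 27.3% at 0.300 h with living ends at 7.44% of the initiator charge, and 73.4% at 1.50 h with 0.885%. Meanwhile initiator went into spent initiator B, which holds 71.7% of the initiator charge at 3.00 h, with 11% left. In the red run at its last reading, 4.00 h, the same number is 285 against an average of 1020, a share of 27.9%.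

The data are calculated on assumed constants; the scatter is artificial.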